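The numbers in the tables were generated by integration for substances that don't exist; the scatter is artificial.

In a one-step world the target forms as fast as starting material meets coupling partner, so the rate goes with the product of both concentrations. The blue run has twice the starting material of the teal run at the same coupling partner, yet at 4.0 min it shows 0.0164 M of target against 0.0154 M. That world is gone, and two colleagues, Ada and Ben, now dispute what replaces it.

| setting | teal | grey | blue | amber | ochre |
|---|---|---|---|---|---|
| starting material | 0.150 M | 0.0750 M | 0.300 M | 0.150 M | 0.450 M |
| coupling partner | 0.375 M | 0.300 M | 0.375 M | 0.375 M | 0.190 M |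
| free catalyst | 0.00450 M | 0.00450 M | 0.00450 M | 0.0130 M | 0.00450 M |
| time |  |  |  |  | 32 min |

| run | time / min | [target] / M |
|---|---|---|
| teal run | 4.0 | 0.0154 |
| teal run | 8.0 | 0.0380 |
| teal run | 12 | 0.0628 |
| teal run | 16 | 0.0817 |
| teal run | 20 | 0.0998 |
| teal run | 24 | 0.1162 |
| teal run | 28 | 0.1296 |
| teal run | 32 | 0.1393 |
| grey run | 4.0 | 0.0097 |
| grey run | 8.0 | 0.0263 |
| grey run | 12 | 0.0417 |
| grey run | 16 | 0.0539 |
| grey run | 20 | 0.0640 |
| grey run | 24 | 0.0684 |
| grey run | 28 | 0.0715 |
| grey run | 32 | 0.0737 |
| blue run | 4.0 | 0.0164 |
| blue run | 8.0 | 0.0432 |
| blue run | 12 | 0.0673 |
| blue run | 16 | 0.0887 |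
| blue run | 20 | 0.1109 |
| blue run | 24 | 0.1295 |
| blue run | 28 | 0.1463 |
| blue run | 32 | 0.1633 |
| amber run | 4.0 | 0.0599 |
| amber run | 8.0 | 0.1203 |
| amber run | 12 | 0.1440 |
| amber run | 16 | 0.1507 |
| amber run | 20 | 0.1511 |
| amber run | 24 | 0.1492 |
| amber run | 28 | 0.1496 |
| amber run | 32 | 0.1502 |

(standard deviation of a reading: 8 × 10⁻⁴ M)

- Overall: starting material + coupling partner -> target, with free catalyst as catalyst.
- Constant volume, constant temperature.
- Readings of a species count what is bound in complexes too.
- An order is taken over about fifteen percent of the charge, up and down.

* reaction order in [free catalyst] at the outset, round the charge of the teal run, defined at two percent of the starting material turned into target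
* reaction order in [starting material] at the outset, round the charge of the teal run, defined at two percent of the starting material turned into target (one fixed amount of target, the same in the runs compared)
* target in the ochre run at 32 min, as a share of the starting material charged

Ben holds that starting material still counts. The grey run, with half the starting material of the teal run, reads 0.0097 M at 4.0 min against 0.0154 M. Its coupling partner is lower too, 0.300 M against 0.375 M, but after dividing that out he still reads an order of 0.345 in starting material. So the ochre run, with 0.450 M, should gain from its large charge.

Ada holds that the coupling partner sets the pace once the catalyst has started. She compares runs with equal partner: from 8.0 min to 12 min, the blue run gains 0.972 of what the teal run gains, an order of −0.0413 as read.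

Her test needs no clock. Take the rate in the blue run over two steps, from 8.0 min to 16 min and from 24 min to 32 min, and divide the later by the earlier: 0.743. The mean [coupling partner] of the two steps stands in the ratio 0.740. The blue run reads as pseudo-first-order in coupling partner over these steps. So she names the rate divided by [coupling partner] the partner rate, w. The two steps read 0.0184 min⁻¹ and 0.0185 min⁻¹, and their mean is 0.0184 min⁻¹.

I side with Ada. If w holds, two flasks with equal free catalyst, both with [starting material] at or above the 0.137 M of the blue run at 32 min, spend the same share of their coupling partner in equal time, and the blue run has spent 43.5% by then. The ochre run, where coupling partner is the limiting reagent, should then make 0.0827 M, which is 18.4% of its starting material. For the free catalyst, I set the amber step from 4.0 min to 8.0 min against the teal step from 8.0 min to 12 min and read an order of 0.839.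

The forecast is Ben's side and stands above my reckoning, at 23%, with orders 1.1 in free catalyst and 0.25 in starting material, the latter on the ground that “Grey is lower, which suggests saturation”.

The simulation gives 18.0% for the ochre run, with orders 0.065 in starting material and 0.94 in free catalyst.

    active catalyst + starting material ⇌ catalyst-substrate complex, settled at all times (65.40 M⁻¹)
    catalyst-substrate complex + coupling partner → target + active catalyst (6.420 M⁻¹ min⁻¹)
    active catalyst + impurity → spent catalyst
    free catalyst + coupling partner → active catalyst + coupling partner (2.106 M⁻¹ min⁻¹)

With one fixed amount of target made, the blue run goes at 0.0043 M min⁻¹ and the teal run at 0.0042 M min⁻¹, on twice the starting material. Ben's view has its region at the end of the grey run. From 28 min to 32 min, [starting material] stands between 0.00350 M and 0.00130 M, and the partner rate reads 0.00242 min⁻¹, less than the blue run's 0.0184 min⁻¹ by a factor of 7.60.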